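**Plan**

- Retrosynthesis: the two O–CH3 bonds of the catechol are cut last. The pyranone of the 7-hydroxycoumarin half (ring B) is cut at C3=C4 and O1–C2 back to a salicylaldehyde. Its benzene ring (ring A) is cut at C5–C6 and C4a–C8a into a four-carbon diene and propynal.
- Feature that allows this: C6 (aryloxy), C7 (hydroxyl), C8 and C8a (lactone oxygen) of ring A are the four carbons of a 4-aryloxyacetoacetate with all three oxygens already in place. C5–C4a is then a two-carbon alkyne unit whose formyl group becomes C4.
- The diene is cut at its O–CH2 bond into 5-hydroxy-6,7-dimethoxycoumarin and methyl 4-chloroacetoacetate. The C5 oxygen of that coumarin goes back to a formyl group placed on isoscopoletin.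
- Forward: the dioxygenated coumarin half is bought intact and oxygenated at C5; O-alkylation and double silylation give the diene; ring A arises by [4+2] cycloaddition and aromatisation; ring B by Wittig olefination and lactonisation; demethylation ends the route.
- Stereochemistry: the target has no stereocentre. The sp3 carbons of the cycloadduct vanish on aromatisation, and the cis C3=C4 bond of ring B is fixed by the lactone ring.

Key step: step 8

Assumption: the enol ether geometries drawn for 8 and 9 are the expected major isomers; they have no bearing on the outcome, because all four sp2 carbons of 9 end up in the aromatic ring.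

**Route**

Step 1
Reactants: 1 isoscopoletin (6-hydroxy-7-methoxy-2H-chromen-2-one)
Product: 2 6-hydroxy-7-methoxy-2-oxo-2H-chromene-5-carbaldehyde
Conditions: MgCl2, Et3N, (CH2O)n, MeCN, reflux; aq. HCl work-up
Reagents that add atoms: paraformaldehyde (formaldehyde), C=O
Why: Magnesium-mediated ortho-formylation of a phenol (Casnati–Skattebøl reaction), in which the magnesium phenoxide delivers formaldehyde to C5, the only free ortho carbon because C7 is blocked, and a second formaldehyde oxidises the benzylic alkoxide to the aldehyde.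

Step 2
Reactants: 2 6-hydroxy-7-methoxy-2-oxo-2H-chromene-5-carbaldehyde
Product: 3 6,7-dimethoxy-2-oxo-2H-chromene-5-carbaldehyde
Conditions: MeI, K2CO3, DMF, 50 °C
Reagents that add atoms: iodomethane, CI
Why: Williamson O-methylation of the phenoxide, to which the aldehyde and the lactone are inert.

Step 3
Reactants: 3 6,7-dimethoxy-2-oxo-2H-chromene-5-carbaldehyde
Product: 5 5-hydroxy-6,7-dimethoxy-2H-chromen-2-one, via aryl formate 4 (not isolated)
Conditions: mCPBA, CH2Cl2, 0 °C → rt; then Et3N, MeOH, rt
Reagents that add atoms: 3-chloroperoxybenzoic acid, O=C(OO)c1cccc(Cl)c1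
Why: Baeyer–Villiger (Dakin-type) oxidation in which the aryl group with its ortho methoxy donor migrates in the Criegee intermediate to give formate 4, which mild methanolysis cleaves without opening the lactone, while the electron-poor C3=C4 bond is not epoxidised.

Step 4
Reactants: 5 5-hydroxy-6,7-dimethoxy-2H-chromen-2-one; 6 methyl 4-chloroacetoacetate
Product: 7 methyl 4-[(6,7-dimethoxy-2-oxo-2H-chromen-5-yl)oxy]-3-oxobutanoate
Conditions: NaH (2.2 equiv), THF–DMF, 0 °C → rt; then dilute HCl to pH 3
Reagents that add atoms: none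
Why: Williamson ether synthesis by SN2 displacement of the primary chloride, in which the second equivalent of NaH holds the keto ester as its enolate and so blocks self-condensation, as in the standard preparation of 4-alkoxy- and 4-aryloxyacetoacetates; the hindered aryl–oxygen bond is thus made on an unhindered CH2.

Step 5
Reactants: 7 methyl 4-[(6,7-dimethoxy-2-oxo-2H-chromen-5-yl)oxy]-3-oxobutanoate
Product: 8 methyl (2Z)-4-[(6,7-dimethoxy-2-oxo-2H-chromen-5-yl)oxy]-3-[(trimethylsilyl)oxy]but-2-enoate
Conditions: TMSCl, Et3N, toluene, rt; filtration under argon, concentration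
Reagents that add atoms: chlorotrimethylsilane, C[Si](C)(C)Cl
Why: O-silylation of the enolised β-keto ester with TMSCl and Et3N, the first stage of the standard two-stage preparation of 1,3-bis(silyl enol ethers).

Step 6
Reactants: 8 methyl (2Z)-4-[(6,7-dimethoxy-2-oxo-2H-chromen-5-yl)oxy]-3-[(trimethylsilyl)oxy]but-2-enoate
Product: 9 5-{[(1Z,3Z)-4-methoxy-2,4-bis(trimethylsilyloxy)buta-1,3-dien-1-yl]oxy}-6,7-dimethoxy-2H-chromen-2-one
Conditions: LiN(SiMe3)2, TMSCl (present from the start), THF, −78 → 0 °C; pentane, filtration under argon; used crude at once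
Reagents that add atoms: chlorotrimethylsilane, C[Si](C)(C)Cl
Why: γ-Deprotonation of the vinylogous ester and O-silylation of the dienolate (second stage of the Chan-type diene preparation), where the aryloxy group acidifies the γ-CH2 enough for the hindered, non-nucleophilic silylamide, which should leave the coumarin lactone and its C4 position alone at −78 °C.

Step 7
Reactants: 10 propiolaldehyde diethyl acetal (3,3-diethoxyprop-1-yne)
Product: 11 propynal
Conditions: H2O, cat. H2SO4, 50–70 °C, aldehyde distilled off as formed into a −78 °C receiver; dried (MgSO4), redistilled into cold toluene; used the same day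
Reagents that add atoms: water, O
Why: Acid-catalysed acetal hydrolysis, driven by distilling the low-boiling aldehyde out of the mixture as it forms.

Step 8
Reactants: 9 5-{[(1Z,3Z)-4-methoxy-2,4-bis(trimethylsilyloxy)buta-1,3-dien-1-yl]oxy}-6,7-dimethoxy-2H-chromen-2-one; 11 propynal (3 equiv)
Product: 14 5-[(6,7-dimethoxy-2-oxo-2H-chromen-5-yl)oxy]-2,4-dihydroxybenzaldehyde, via cyclohexadiene cycloadduct 12 (not isolated), via bis-silyl ether 13 (not isolated)
Conditions: toluene, −20 °C → 50 °C (sealed tube), no Lewis acid; then 1 M HCl, THF, rt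
Reagents that add atoms: none
Why: The electron-rich diene 9 and the polarised triple bond of propynal 11 should combine without a Lewis acid in a normal-electron-demand [4+2] cycloaddition (concerted but asynchronous, or a Mukaiyama–Michael addition followed by ring closure, with the same outcome) that forms C5–C6 and C4a–C8a and gives cyclohexa-1,4-diene 12. The closest known reaction type is the Diels–Alder reaction of 1-alkoxy-1,3-bis(silyloxy)buta-1,3-dienes (Chan and Brassard type) with acetylenic carbonyl dienophiles followed by aromatisation to resorcinol derivatives, the aryloxy group on the diene terminus being the only extension. Ring A, the single ring formed, is closed by this intermolecular [4+2] cycloaddition as a six-membered carbocycle. No stereocentre survives: the two sp3 carbons of 12 (C6 and C8a) are erased when methanol is lost across the ring to give 13, and the aryloxy group cannot leave instead because C8a carries no hydrogen and C5 and C7 are sp2. The step needs regioselectivity, secured by the push of the 1,1-dioxygenated and 3-silyloxy carbons onto the aryloxy-bearing terminus, which therefore bonds to the β-carbon of the ynal and puts the formyl group ortho to the C8a oxygen, and chemoselectivity for the triple bond over the aldehyde, secured by the absence of any Lewis acid. Dilute acid then removes both silyl groups to give 14.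

Step 9
Reactants: 14 5-[(6,7-dimethoxy-2-oxo-2H-chromen-5-yl)oxy]-2,4-dihydroxybenzaldehyde; 15 ethyl (triphenylphosphoranylidene)acetate (2 equiv)
Product: 18 6-[(6,7-dimethoxy-2-oxo-2H-chromen-5-yl)oxy]-7-hydroxy-2H-chromen-2-one, via E-cinnamate 16 (not isolated), via Z-cinnamate 17 (not isolated)
Conditions: PhNEt2, reflux (ca. 215 °C), N2
Reagents that add atoms: none
Why: Wittig olefination with a stabilised ylide followed, at the boiling point of N,N-diethylaniline, by E to Z isomerisation of the cinnamate and lactonisation onto the ortho hydroxyl, a known one-flask coumarin synthesis from salicylaldehydes that tolerates a free para hydroxyl.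

Step 10
Reactants: 18 6-[(6,7-dimethoxy-2-oxo-2H-chromen-5-yl)oxy]-7-hydroxy-2H-chromen-2-one
Product: 19 6-[(6,7-dihydroxy-2-oxo-2H-chromen-5-yl)oxy]-7-hydroxy-2H-chromen-2-one (CNP0197949.0)
Conditions: BBr3 (6 equiv), CH2Cl2, −78 °C → rt; then MeOH, H2O
Reagents that add atoms: none
Why: Lewis-acid cleavage of aryl methyl ethers with BBr3 (bromide attacks the methyl group of the boron-bound ether), which the diaryl ether, having no alkyl carbon to attack, and both lactones should survive.

**Compound list**

1 | isoscopoletin (6-hydroxy-7-methoxy-2H-chromen-2-one) | COc1cc2oc(=O)ccc2cc1O | starting material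
2 | 6-hydroxy-7-methoxy-2-oxo-2H-chromene-5-carbaldehyde | COc1cc2oc(=O)ccc2c(C=O)c1O | intermediate
3 | 6,7-dimethoxy-2-oxo-2H-chromene-5-carbaldehyde | COc1cc2oc(=O)ccc2c(C=O)c1OC | intermediate
4 | 6,7-dimethoxy-2-oxo-2H-chromen-5-yl formate | COc1cc2oc(=O)ccc2c(OC=O)c1OC | intermediate
5 | 5-hydroxy-6,7-dimethoxy-2H-chromen-2-one | COc1cc2oc(=O)ccc2c(O)c1OC | intermediate
6 | methyl 4-chloroacetoacetate (methyl 4-chloro-3-oxobutanoate) | COC(=O)CC(=O)CCl | starting material
7 | methyl 4-[(6,7-dimethoxy-2-oxo-2H-chromen-5-yl)oxy]-3-oxobutanoate | COC(=O)CC(=O)COc1c(OC)c(OC)cc2oc(=O)ccc12 | intermediate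
8 | methyl (2Z)-4-[(6,7-dimethoxy-2-oxo-2H-chromen-5-yl)oxy]-3-[(trimethylsilyl)oxy]but-2-enoate | COC(=O)/C=C(\O[Si](C)(C)C)COc1c(OC)c(OC)cc2oc(=O)ccc12 | intermediate
9 | 5-{[(1Z,3Z)-4-methoxy-2,4-bis(trimethylsilyloxy)buta-1,3-dien-1-yl]oxy}-6,7-dimethoxy-2H-chromen-2-one | CO/C(O[Si](C)(C)C)=C/C(O[Si](C)(C)C)=C/Oc1c(OC)c(OC)cc2oc(=O)ccc12 | intermediate
10 | propiolaldehyde diethyl acetal (3,3-diethoxyprop-1-yne) | CCOC(OCC)C#C | starting material
11 | propynal | C#CC=O | intermediate
12 | 3-[(6,7-dimethoxy-2-oxo-2H-chromen-5-yl)oxy]-6-methoxy-4,6-bis[(trimethylsilyl)oxy]cyclohexa-1,4-diene-1-carbaldehyde (mixture of diastereomers at C3 and C6) | COC1(O[Si](C)(C)C)C=C(O[Si](C)(C)C)C(Oc2c(OC)c(OC)cc3oc(=O)ccc23)C=C1C=O | intermediate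
13 | 5-[(6,7-dimethoxy-2-oxo-2H-chromen-5-yl)oxy]-2,4-bis[(trimethylsilyl)oxy]benzaldehyde | O=Cc1cc(Oc2c(OC)c(OC)cc3oc(=O)ccc23)c(O[Si](C)(C)C)cc1O[Si](C)(C)C | intermediate
14 | 5-[(6,7-dimethoxy-2-oxo-2H-chromen-5-yl)oxy]-2,4-dihydroxybenzaldehyde | O=Cc1cc(Oc2c(OC)c(OC)cc3oc(=O)ccc23)c(O)cc1O | intermediate
15 | ethyl (triphenylphosphoranylidene)acetate | CCOC(=O)C=P(c1ccccc1)(c1ccccc1)c1ccccc1 | starting material
16 | ethyl (2E)-3-{5-[(6,7-dimethoxy-2-oxo-2H-chromen-5-yl)oxy]-2,4-dihydroxyphenyl}prop-2-enoate | CCOC(=O)/C=C/c1cc(Oc2c(OC)c(OC)cc3oc(=O)ccc23)c(O)cc1O | intermediate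
17 | ethyl (2Z)-3-{5-[(6,7-dimethoxy-2-oxo-2H-chromen-5-yl)oxy]-2,4-dihydroxyphenyl}prop-2-enoate | CCOC(=O)/C=C\c1cc(Oc2c(OC)c(OC)cc3oc(=O)ccc23)c(O)cc1O | intermediate
18 | 6-[(6,7-dimethoxy-2-oxo-2H-chromen-5-yl)oxy]-7-hydroxy-2H-chromen-2-one | O=c1ccc2cc(Oc3c(OC)c(OC)cc4oc(=O)ccc34)c(O)cc2o1 | intermediate
19 | 6-[(6,7-dihydroxy-2-oxo-2H-chromen-5-yl)oxy]-7-hydroxy-2H-chromen-2-one | O=c1ccc2cc(Oc3c(O)c(O)cc4oc(=O)ccc34)c(O)cc2o1 | target

**Count and risks**

Total steps: 10. Longest linear sequence: 9 steps (steps 1–6 and 8–10, from isoscopoletin); step 7 is a one-step side branch.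

Steps most likely to fail:

1. Step 8 (cycloaddition and aromatisation). Propynal may polymerise, or the diene may lose its silyl groups to traces of acid or ethanol in the distillate, faster than the two partners combine. Fallback: diene 9 is combined instead with 2-bromoacrolein (C=C(Br)C=O), a stable and very reactive alkene dienophile that serves as a propynal equivalent (toluene, −40 °C → rt). The nucleophilic diene terminus again bonds to the β-carbon and should give 1-bromo-5-[(6,7-dimethoxy-2-oxo-2H-chromen-5-yl)oxy]-2-methoxy-2,4-bis[(trimethylsilyl)oxy]cyclohex-3-ene-1-carbaldehyde F1. DBU then removes HBr to give the same cyclohexadiene 12, which loses methanol to 13 and is desilylated with 1 M HCl in THF. The fallback sets out from 9 and comes back to the route at 14.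

2. Step 4 (O-alkylation). The enolate of the chloroacetoacetate may condense with itself or be alkylated on carbon faster than the hindered phenoxide of 5 displaces chloride. Fallback: 5 is alkylated with methyl (2E)-4-bromo-3-methoxybut-2-enoate (K2CO3, acetone, reflux), a masked acetoacetate that cannot enolise toward the halide, to give methyl (2E)-4-[(6,7-dimethoxy-2-oxo-2H-chromen-5-yl)oxy]-3-methoxybut-2-enoate F2. Hydrolysis of the enol ether with 2 M HCl in THF at 40 °C then gives the β-keto ester. The fallback sets out from 5 and comes back at 7.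

3. Step 3 (Baeyer–Villiger oxidation). In the Criegee intermediate hydride may migrate instead of the doubly ortho-substituted aryl group, whose 6-methoxy donor is twisted out of conjugation, so that the carboxylic acid forms in place of the formate. Fallback: the aldehyde is avoided altogether. Isoscopoletin 1 is brominated at its only free position ortho to the hydroxyl (NBS, MeCN, 0 °C) to give 5-bromo-6-hydroxy-7-methoxy-2H-chromen-2-one F3. Methylation (MeI, K2CO3, DMF) gives 5-bromo-6,7-dimethoxy-2H-chromen-2-one F4. Miyaura borylation (B2pin2, PdCl2(dppf), KOAc, dioxane, 90 °C) gives 6,7-dimethoxy-5-(4,4,5,5-tetramethyl-1,3,2-dioxaborolan-2-yl)-2H-chromen-2-one F5, and oxidation of the carbon–boron bond (NaBO3·4H2O, THF–H2O, rt) gives the phenol. The fallback sets out from 1 and comes back at 5.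

**Further compounds**

F1 | step 8 | 1-bromo-5-[(6,7-dimethoxy-2-oxo-2H-chromen-5-yl)oxy]-2-methoxy-2,4-bis[(trimethylsilyl)oxy]cyclohex-3-ene-1-carbaldehyde | COC1(O[Si](C)(C)C)C=C(O[Si](C)(C)C)C(Oc2c(OC)c(OC)cc3oc(=O)ccc23)CC1(Br)C=O
F2 | step 4 | methyl (2E)-4-[(6,7-dimethoxy-2-oxo-2H-chromen-5-yl)oxy]-3-methoxybut-2-enoate | COC(=O)/C=C(/OC)COc1c(OC)c(OC)cc2oc(=O)ccc12
F3 | step 3 | 5-bromo-6-hydroxy-7-methoxy-2H-chromen-2-one | COc1cc2oc(=O)ccc2c(Br)c1O
F4 | step 3 | 5-bromo-6,7-dimethoxy-2H-chromen-2-one | COc1cc2oc(=O)ccc2c(Br)c1OC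
F5 | step 3 | 6,7-dimethoxy-5-(4,4,5,5-tetramethyl-1,3,2-dioxaborolan-2-yl)-2H-chromen-2-one | COc1cc2oc(=O)ccc2c(B3OC(C)(C)C(C)(C)O3)c1OC
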